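## Retrosynthetic overview

1. The silyl group and the two acyl groups come off last; both primary alcohols come from one reduction of a diester, and the 8‑methyl‑Δ7 and 13E alkenes from one double methylation of a bis(enol triflate).
2. Ring B is made last by a one‑carbon ring expansion: a 1‑vinyl trans‑hydrindan‑1‑ol takes up the radical of methyl 4‑bromoacetoacetate and C10 shifts from C8 to C9. This gives the C8 ketone, the C9 centre and C11–C15 in one step.
3. The hydrindanol comes from a trans‑hydrindenone by hydroboration (C2), vinyl addition and C4 methylation.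
4. Ring A is closed by metathesis on a 2,2,3‑trisubstituted cyclopentanone made by an asymmetric Michael addition–allylation of 2‑methylcyclopentenone.
5. Ring order: five‑membered ring (bought) → ring A (metathesis) → ring B (expansion of the five‑membered ring).

Assumption: labdane numbering (C1–C20) and α/β (C10 methyl = β) are used for all intermediates; the five‑membered ring of the hydrindanes is C5–C6–C7–C8–C10.

## Route

Step 1
Reactants: 1 2‑methylcyclopent‑2‑en‑1‑one; 2 methyl but‑3‑enoate; 3 allyl bromide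
Product: 6 methyl 2‑[(1S,2S)‑2‑allyl‑2‑methyl‑3‑oxocyclopentyl]but‑3‑enoate (both C4 epimers), via lithium dienolate 4 (not isolated), via lithium enolate adduct 5 (not isolated)
Conditions: LiN(i‑Pr)2 (1.05 equiv), threo‑1,2‑dimethoxy‑1,2‑diphenylethane (1.2 equiv, whichever enantiomer leads to (1S,2S)‑6), toluene, −78 °C; 1; then 3, DMPU, −78 to −40 °C
Reagents that add atoms: none
Why: Proposed new method: the C2‑symmetric diether chelates the lithium dienolate of 2 and shields one face of the aggregate, so its α‑carbon adds to the Re face of C3 of enone 1 (sets C5); the resulting tetrasubstituted lithium enolate is allylated anti to the new C5 substituent (sets C10, trans); the C4 centre forms as a mixture that is erased in step 7; closest known reaction types are chiral‑diether‑mediated asymmetric Michael additions of lithium ester enolates to enoates and the racemic tandem Michael addition–alkylation of 2‑methylcyclopentenone.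

Step 2
Reactants: 6 methyl 2‑[(1S,2S)‑2‑allyl‑2‑methyl‑3‑oxocyclopentyl]but‑3‑enoate
Product: 7 methyl 7a‑methyl‑1‑oxo‑2,3,3a,4,7,7a‑hexahydro‑1H‑indene‑4‑carboxylate (trans‑fused; Δ2; 8‑oxo)
Conditions: second‑generation Grubbs catalyst RuCl2(=CHPh)(H2IMes)(PCy3) (3 mol%), CH2Cl2, 40 °C
Reagents that add atoms: none
Why: Ring‑closing olefin metathesis between the vinyl and allyl groups (trans on the cyclopentanone) closes ring A as a Δ2 cyclohexene and leaves C5 and C10 untouched.

Step 3
Reactants: 7 trans‑hydrindenone ester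
Product: 9 methyl 2α,8β‑dihydroxy‑10β‑methyl‑trans‑hydrindane‑4‑carboxylate, via bis‑boron adduct 8 (not isolated)
Conditions: 9‑BBN (4 equiv), THF, 65 °C; then H2O2, aq NaOAc, 0 to 23 °C
Reagents that add atoms: hydrogen peroxide, OO
Why: Hydroboration–oxidation: 9‑BBN adds syn from the α‑face (away from the axial C10 methyl) with boron on C2 (C3 is flanked by the branched C4), which sets the equatorial 2α‑hydroxyl; the hindered ketone is reduced from the same face to the 8β‑alcohol, whose configuration does not matter.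

Step 4
Reactants: 9 2α,8β‑diol
Product: 10 methyl 2α‑(tert‑butyldimethylsilyloxy)‑8β‑hydroxy‑10β‑methyl‑trans‑hydrindane‑4‑carboxylate
Conditions: TBSCl (1.05 equiv), imidazole, DMF, 0 °C
Reagents that add atoms: tert‑butyldimethylsilyl chloride, CC(C)(C)[Si](C)(C)Cl
Why: Selective silylation: the unhindered equatorial C2 hydroxyl reacts much faster than the C8 hydroxyl next to the quaternary C10.

Step 5
Reactants: 10 2α‑silyl ether 8β‑alcohol
Product: 11 methyl 2α‑(tert‑butyldimethylsilyloxy)‑10β‑methyl‑8‑oxo‑trans‑hydrindane‑4‑carboxylate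
Conditions: Dess–Martin periodinane, CH2Cl2, 23 °C
Reagents that add atoms: none
Why: Dess–Martin oxidation returns the C8 ketone under neutral conditions; no retained stereocentre is affected.

Step 6
Reactants: 11 C8 ketone; 12 vinylmagnesium bromide
Product: 13 methyl 2α‑(tert‑butyldimethylsilyloxy)‑8β‑hydroxy‑10β‑methyl‑8α‑vinyl‑trans‑hydrindane‑4‑carboxylate
Conditions: CeCl3, THF, −78 °C
Reagents that add atoms: none
Why: Organocerium 1,2‑addition (non‑basic, so the enolisable ketone and the ester survive) occurs from the α‑face opposite the angular methyl; the new C8 centre is destroyed in step 9.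

Step 7
Reactants: 13 vinyl carbinol
Product: 15 methyl 2α‑(tert‑butyldimethylsilyloxy)‑8β‑hydroxy‑4α,10β‑dimethyl‑8α‑vinyl‑trans‑hydrindane‑4β‑carboxylate, via dilithium alkoxide enolate 14 (not isolated)
Conditions: LiN(i‑Pr)2 (2.3 equiv), THF, −78 to −40 °C; then MeI, −78 °C
Reagents that add atoms: iodomethane, CI
Why: Ester enolate alkylation: the exocyclic C4 enolate takes methyl iodide from the equatorial α‑direction, away from the axial C10 methyl, which sets C4 (4α‑CH3, ester axial β) and converges both C4 epimers.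

Step 8
Reactants: 16 methyl acetoacetate
Product: 17 methyl 4‑bromo‑3‑oxobutanoate
Conditions: Br2 (1.0 equiv), CHCl3, 0 to 23 °C, then 16 h at 23 °C
Reagents that add atoms: bromine, BrBr
Why: Bromination of the β‑keto ester followed by acid‑mediated isomerisation of the 2‑bromo to the preferred 4‑bromo isomer, the standard preparation of 4‑haloacetoacetates.

Step 9
Reactants: 15 4α‑methyl vinyl carbinol; 17 methyl 4‑bromo‑3‑oxobutanoate
Product: 18 methyl 2α‑(tert‑butyldimethylsilyloxy)‑9β‑(5‑methoxy‑3,5‑dioxopentyl)‑4α,10β‑dimethyl‑8‑oxo‑trans‑decalin‑4β‑carboxylate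
Conditions: 17 (1.5 equiv), fac‑tris(2‑phenylpyridinato)iridium Ir(ppy)3 (1 mol%), 2,6‑lutidine, MeCN, blue LEDs, 23 °C
Reagents that add atoms: none
Why: Proposed new method: electron transfer from the excited trivalent‑iridium photocatalyst to 17 gives an electrophilic α‑keto radical that adds to the terminal vinyl carbon; oxidation of the C9 radical by tetravalent iridium (or bromine‑atom transfer then ionisation) triggers a semipinacol 1,2‑shift of the quaternary C10 from C8 to C9, forming ring B, the C8 ketone and the C11–C12 bond, with the side chain eclipsing the C–O bond in the shift and so ending equatorial (9β, also the thermodynamic α‑keto epimer); closest known reaction type is the photoredox radical‑addition/semipinacol ring expansion of 1‑(1‑arylvinyl)cyclobutanols, here extended to an unstrained, non‑benzylic vinylcyclopentanol.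

Step 10
Reactants: 18 decalone β‑keto ester
Product: 20 Δ7‑8‑triflyloxy (13Z)‑13‑triflyloxy enoate (bis(enol triflate) of 18), via dipotassium bis‑enolate 19 (not isolated)
Conditions: KN(SiMe3)2 (2.3 equiv), THF, −78 °C (inverse addition); then PhNTf2 (2.5 equiv), −78 to 0 °C
Reagents that add atoms: N‑phenylbis(trifluoromethanesulfonimide), O=S(=O)(N(c1ccccc1)S(=O)(=O)C(F)(F)F)C(F)(F)F
Why: Double enolate O‑triflation: the chelated potassium enolate of the β‑keto ester gives the Z enol triflate, and kinetic deprotonation of the ketone at the C7 methylene (not the hindered C9 methine) gives the Δ7 enol triflate, so C9 is not epimerised.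

Step 11
Reactants: 20 bis(enol triflate)
Product: 21 dimethyl 2α‑(tert‑butyldimethylsilyloxy)labda‑7,13E‑diene‑15,19‑dioate
Conditions: MeZnCl (4 equiv), Pd(PPh3)4 (5 mol%), THF, 50 °C
Reagents that add atoms: methylzinc chloride, C[Zn]Cl
Why: Negishi cross‑coupling: both alkenyl triflates exchange for methyl with retention of alkene geometry, which fixes the 8‑methyl‑Δ7 unit and the 13E enoate.

Step 12
Reactants: 21 diene diester
Product: 22 2α‑(tert‑butyldimethylsilyloxy)labda‑7,13E‑diene‑15,19‑diol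
Conditions: i‑Bu2AlH (6 equiv), CH2Cl2, −78 to 0 °C; Rochelle salt work‑up
Reagents that add atoms: none
Why: Hydride reduction of both esters: 1,2‑reduction of the enoate gives the E allylic alcohol and the hindered axial C19 ester gives the neopentyl alcohol; the silyl ether is inert.

Step 13
Reactants: 22 15,19‑diol; 23 succinic anhydride
Product: 25 methyl 2α‑(tert‑butyldimethylsilyloxy)‑19‑hydroxylabda‑7,13E‑dien‑15‑yl succinate, via hemisuccinate 24 (not isolated)
Conditions: 23 (1.1 equiv), DMAP (cat.), Et3N, CH2Cl2, 0 °C; then Me3SiCHN2, MeOH–toluene, 0 °C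
Reagents that add atoms: (trimethylsilyl)diazomethane, C[Si](C)(C)C=[N+]=[N-]
Why: Chemoselective acylation: the unhindered allylic C15 hydroxyl opens the anhydride far faster than the axial neopentyl C19 hydroxyl, and the free acid is then esterified by the diazoalkane.

Step 14
Reactants: 25 15‑(methyl succinate) 19‑alcohol; 26 3‑methylbutanoyl chloride
Product: 27 2‑O‑tert‑butyldimethylsilyl ether of the target
Conditions: 26 (3 equiv), pyridine, DMAP (cat.), CH2Cl2, 23 °C
Reagents that add atoms: none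
Why: DMAP‑catalysed acylation of the only free hydroxyl (C19) with the acid chloride.

Step 15
Reactants: 27 silyl‑protected target
Product: 28 CNP0118741.1, labda‑7,13E‑diene‑2α,15,19‑triol 15‑(methyl succinate) 19‑(3‑methylbutanoate)
Conditions: HF·pyridine, pyridine, THF, 0 to 23 °C
Reagents that add atoms: none
Why: Fluoride desilylation under buffered conditions that leave the three esters and both trisubstituted alkenes intact.

## Compound list

1 | 2‑methylcyclopent‑2‑en‑1‑one | CC1=CCCC1=O | starting material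
2 | methyl but‑3‑enoate | COC(=O)CC=C | starting material
3 | allyl bromide | C=CCBr | starting material
4 | lithium dienolate of 2 (lithium 1‑methoxybuta‑1,3‑dien‑1‑olate) | COC(O[Li])=CC=C | intermediate
5 | lithium enolate of the 1,4‑adduct (C5 set; C8–OLi, C8=C10) | [Li]OC1=C(C)[C@H](C(C=C)C(=O)OC)CC1 | intermediate
6 | methyl 2‑[(1S,2S)‑2‑allyl‑2‑methyl‑3‑oxocyclopentyl]but‑3‑enoate (C4 epimers) | C=CC[C@]1(C)C(=O)CC[C@H]1C(C=C)C(=O)OC | intermediate
7 | methyl 7a‑methyl‑1‑oxo‑2,3,3a,4,7,7a‑hexahydro‑1H‑indene‑4‑carboxylate, trans‑fused (5α‑H, 10β‑CH3, Δ2, 8‑oxo; C4 epimers) | O=C1CC[C@H]2C(C(=O)OC)C=CC[C@]12C | intermediate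
8 | bis(9‑BBN) adduct of 7 (C2α–B, C8β–O–B) | O(B1C2CCCC1CCC2)[C@H]1CC[C@H]2C(C(=O)OC)C[C@H](B3C4CCCC3CCC4)C[C@]12C | intermediate
9 | methyl 2α,8β‑dihydroxy‑10β‑methyl‑trans‑hydrindane‑4‑carboxylate (C4 epimers) | O[C@H]1CC[C@H]2C(C(=O)OC)C[C@H](O)C[C@]12C | intermediate
10 | 2α‑O‑TBS ether of 9 | O[C@H]1CC[C@H]2C(C(=O)OC)C[C@H](O[Si](C)(C)C(C)(C)C)C[C@]12C | intermediate
11 | 8‑ketone of 10 | O=C1CC[C@H]2C(C(=O)OC)C[C@H](O[Si](C)(C)C(C)(C)C)C[C@]12C | intermediate
12 | vinylmagnesium bromide | C=C[Mg]Br | starting material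
13 | 8α‑vinyl‑8β‑hydroxy hydrindane ester (C4 epimers) | C=C[C@]1(O)CC[C@H]2C(C(=O)OC)C[C@H](O[Si](C)(C)C(C)(C)C)C[C@]12C | intermediate
14 | dilithium alkoxide / ester enolate of 13 | C=C[C@]1(O[Li])CC[C@H]2C(=C(OC)O[Li])C[C@H](O[Si](C)(C)C(C)(C)C)C[C@]12C | intermediate
15 | 4α‑methyl‑4β‑methoxycarbonyl‑8α‑vinyl‑8β‑hydroxy hydrindane (2α‑OTBS, 5α‑H, 10β‑CH3) | C=C[C@]1(O)CC[C@H]2[C@@](C)(C(=O)OC)C[C@H](O[Si](C)(C)C(C)(C)C)C[C@]12C | intermediate
16 | methyl acetoacetate | COC(=O)CC(C)=O | starting material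
17 | methyl 4‑bromo‑3‑oxobutanoate | COC(=O)CC(=O)CBr | intermediate
18 | 8‑oxo trans‑decalin with 9β‑CH2CH2C(=O)CH2CO2Me, 4β‑CO2Me, 4α‑CH3, 10β‑CH3, 2α‑OTBS | COC(=O)CC(=O)CC[C@H]1C(=O)CC[C@H]2[C@@](C)(C(=O)OC)C[C@H](O[Si](C)(C)C(C)(C)C)C[C@]12C | intermediate
19 | dipotassium bis‑enolate of 18 | COC(=O)/C=C(\O[K])CC[C@H]1C(O[K])=CC[C@H]2[C@@](C)(C(=O)OC)C[C@H](O[Si](C)(C)C(C)(C)C)C[C@]12C | intermediate
20 | bis(enol triflate): Δ7‑8‑OTf and (13Z)‑13‑OTf enoate | COC(=O)/C=C(\OS(=O)(=O)C(F)(F)F)CC[C@H]1C(OS(=O)(=O)C(F)(F)F)=CC[C@H]2[C@@](C)(C(=O)OC)C[C@H](O[Si](C)(C)C(C)(C)C)C[C@]12C | intermediate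
21 | dimethyl 2α‑(tert‑butyldimethylsilyloxy)labda‑7,13E‑diene‑15,19‑dioate | COC(=O)/C=C(\C)CC[C@H]1C(C)=CC[C@H]2[C@@](C)(C(=O)OC)C[C@H](O[Si](C)(C)C(C)(C)C)C[C@]12C | intermediate
22 | 2α‑(tert‑butyldimethylsilyloxy)labda‑7,13E‑diene‑15,19‑diol | OC/C=C(\C)CC[C@H]1C(C)=CC[C@H]2[C@@](C)(CO)C[C@H](O[Si](C)(C)C(C)(C)C)C[C@]12C | intermediate
23 | succinic anhydride | O=C1CCC(=O)O1 | starting material
24 | 15‑hemisuccinate of 22 | OC(=O)CCC(=O)OC/C=C(\C)CC[C@H]1C(C)=CC[C@H]2[C@@](C)(CO)C[C@H](O[Si](C)(C)C(C)(C)C)C[C@]12C | intermediate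
25 | 15‑(methyl succinate) of 22 | COC(=O)CCC(=O)OC/C=C(\C)CC[C@H]1C(C)=CC[C@H]2[C@@](C)(CO)C[C@H](O[Si](C)(C)C(C)(C)C)C[C@]12C | intermediate
26 | 3‑methylbutanoyl chloride (isovaleryl chloride) | CC(C)CC(=O)Cl | starting material
27 | 2‑O‑TBS ether of the target | COC(=O)CCC(=O)OC/C=C(\C)CC[C@H]1C(C)=CC[C@H]2[C@@](C)(COC(=O)CC(C)C)C[C@H](O[Si](C)(C)C(C)(C)C)C[C@]12C | intermediate
28 | CNP0118741.1, labda‑7,13E‑diene‑2α,15,19‑triol 15‑(methyl succinate) 19‑(3‑methylbutanoate) (5α‑H, 9β side chain, 10β‑CH3, 4α‑CH3) | COC(=O)CCC(=O)OC/C=C(\C)CC[C@H]1C(C)=CC[C@H]2[C@@](C)(COC(=O)CC(C)C)C[C@H](O)C[C@]12C | target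

## Step count and risks

Total steps: 15. Longest linear sequence: 14 (steps 1–7 and 9–15; step 8 makes reagent 17).

The three steps most likely to fail are steps 1, 9 and 10.

Step 1 (new asymmetric coupling; risks are low enantioselectivity, 1,2‑addition, and proton transfer from C4–H to the ketone enolate before allylation). The fallback uses known chemistry, sets out from 1, 2 and 3 and comes back at 9. The same tandem Michael addition–allylation is run without the chiral ligand (LiN(i‑Pr)2, THF, DMPU), which gives 6 together with the enantiomer of ketone 6 F1. Metathesis as in step 2 gives 7 together with the enantiomer of hydrindenone 7 F2. An oxazaborolidine‑catalysed reduction ((R)‑2‑methyl‑CBS‑oxazaborolidine, catecholborane, −40 °C, stopped near 45% conversion) is then used as a kinetic resolution: the matched enantiomer 7 is reduced from the α‑face to the 8β‑hydroxy Δ2‑hydrindene ester F3, while F2 stays as the ketone and is removed by chromatography. Hydroboration–oxidation of F3 with 9‑BBN and H2O2 as in step 3 gives 9.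

Step 9 (new ring expansion; risks are a C9 radical that is not oxidised and so no shift, or epoxide formation from a bromohydrin). The fallback uses known chemistry, sets out from 15 and comes back at 18. Hydroxyl‑directed epoxidation of the vinyl group (VO(acac)2 cat., t‑BuOOH, CH2Cl2) gives the 8‑(oxiranyl) carbinol F4. A Lewis‑acid semipinacol rearrangement of this 2,3‑epoxy alcohol (BF3·OEt2, CH2Cl2, −78 °C) moves C10 from C8 to C9 and gives the 9β‑(hydroxymethyl)‑8‑oxo decalin F5. PPh3, I2 and imidazole give the 9β‑(iodomethyl) ketone F6. Alkylation of the γ‑carbon of the dianion of methyl acetoacetate 16 (NaH, then n‑BuLi, THF, 0 °C) with F6 gives 18; elimination to the exocyclic enone followed by conjugate addition of the same dianion leads to the same product.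

Step 10 (risks are intramolecular aldol of the 1,5‑dicarbonyl unit under base and incomplete or non‑selective double triflation). The fallback sets out from 18 and comes back at 21 by treating the two carbonyl groups one after the other. NaH (1.05 equiv) then ClP(O)(OEt)2 converts only the β‑keto ester into the (13Z)‑enol diethyl phosphate F7. Me2CuLi (Et2O, −78 to −45 °C) replaces the phosphate with retention and gives the 13E‑enoate 8‑ketone F8. LiN(i‑Pr)2 then PhNTf2 at −78 °C gives the Δ7 enol triflate F9. Pd(PPh3)4 and MeZnCl as in step 11 give 21.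

Further compounds

F1 | step 1 | enantiomer of 6, methyl 2‑[(1R,2R)‑2‑allyl‑2‑methyl‑3‑oxocyclopentyl]but‑3‑enoate | C=CC[C@@]1(C)C(=O)CC[C@@H]1C(C=C)C(=O)OC
F2 | step 1 | enantiomer of 7 | O=C1CC[C@@H]2C(C(=O)OC)C=CC[C@@]12C
F3 | step 1 | methyl 8β‑hydroxy‑10β‑methyl‑Δ2‑trans‑hydrindene‑4‑carboxylate (C4 epimers) | O[C@H]1CC[C@H]2C(C(=O)OC)C=CC[C@]12C
F4 | step 9 | 8‑(oxiran‑2‑yl)‑8β‑hydroxy analogue of 15 (both epoxide epimers) | C1OC1[C@]2(O)CC[C@H]3[C@@](C)(C(=O)OC)C[C@H](O[Si](C)(C)C(C)(C)C)C[C@]23C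
F5 | step 9 | 9β‑(hydroxymethyl)‑8‑oxo trans‑decalin (4β‑CO2Me, 2α‑OTBS) | OC[C@H]1C(=O)CC[C@H]2[C@@](C)(C(=O)OC)C[C@H](O[Si](C)(C)C(C)(C)C)C[C@]12C
F6 | step 9 | 9β‑(iodomethyl)‑8‑oxo trans‑decalin (4β‑CO2Me, 2α‑OTBS) | IC[C@H]1C(=O)CC[C@H]2[C@@](C)(C(=O)OC)C[C@H](O[Si](C)(C)C(C)(C)C)C[C@]12C
F7 | step 10 | (13Z)‑enol diethyl phosphate of 18 (C8 ketone kept) | COC(=O)/C=C(\OP(=O)(OCC)OCC)CC[C@H]1C(=O)CC[C@H]2[C@@](C)(C(=O)OC)C[C@H](O[Si](C)(C)C(C)(C)C)C[C@]12C
F8 | step 10 | 13E‑enoate 8‑ketone (17‑nor‑8‑oxo analogue of 21) | COC(=O)/C=C(\C)CC[C@H]1C(=O)CC[C@H]2[C@@](C)(C(=O)OC)C[C@H](O[Si](C)(C)C(C)(C)C)C[C@]12C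
F9 | step 10 | Δ7‑8‑triflyloxy 13E‑enoate | COC(=O)/C=C(\C)CC[C@H]1C(OS(=O)(=O)C(F)(F)F)=CC[C@H]2[C@@](C)(C(=O)OC)C[C@H](O[Si](C)(C)C(C)(C)C)C[C@]12C
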